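**Strategy.** Both dihydrobenzofurans are cut at their C2–aryl bonds, because each C2 aryl carbon is the ortho/para-activated carbon of a resorcinol-type ring. The route rests on the second cut. C2 of the bromo dihydrobenzofuran (later the styryl-bearing ring) is held at acetal level as an anomeric benzoate. Acid ionises it to a 2-oxocarbenium ion, which alkylates C7 of the benzo ring of the other dihydrobenzofuran, the only arene carbon ortho to ring O1 and para to O–C4 that no silyloxy group flanks. This one step joins the halves and sets C2 trans to the C3 aryl group. The C3 centres come from phosphoric-acid-catalysed [4+1] annulations of o-quinone methides with a diazoketone.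

Key step: step 15

Remark: TIPS = triisopropylsilyl, TBS = tert-butyldimethylsilyl; "TIPSO" in a name means triisopropylsilyloxy.
Assumption: the sense of induction of the chiral phosphoric acid in steps 6 and 13 cannot be fixed on paper; the catalyst enantiomer that gives the (3S) series is chosen by trial.

**Step 1**
Reactants: 1 5-bromobenzene-1,3-diol
Product: 2 1-bromo-3,5-bis(TIPSO)benzene
Conditions: TIPSCl (2.3 eq), imidazole, DMF, rt
Reagents that add atoms: chlorotriisopropylsilane, CC(C)[Si](Cl)(C(C)C)C(C)C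
Why: Standard phenol silylation; TIPS ethers should survive the Grignard, peracid and Lewis acid steps and shield their ortho positions in the later Friedel–Crafts steps.

**Step 2**
Reactants: 2 1-bromo-3,5-bis(TIPSO)benzene
Product: 3 [3,5-bis(TIPSO)phenyl]magnesium bromide, kept as a titrated THF stock solution under argon
Conditions: Mg turnings (I2 crystal to activate), THF, 50 °C; titration; one batch divided between steps 5 and 12
Reagents that add atoms: magnesium, [Mg]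
Why: Grignard reagent formation by insertion of magnesium into the aryl C–Br bond, to which the aryl silyl ethers are inert, so that one stock solution can serve both carbonyl additions.

**Step 3**
Reactants: 4 2-bromo-1-phenylethan-1-one
Product: 5 2-diazo-1-phenylethan-1-one
Conditions: TsNHNHTs (2 eq), DBU (5 eq), THF, 0 °C
Reagents that add atoms: N,N'-ditosylhydrazine, Cc1ccc(cc1)S(=O)(=O)NNS(=O)(=O)c1ccc(C)cc1
Why: N-alkylation of the bis-sulfonylhydrazine followed by two base-induced sulfinate eliminations (Bamford–Stevens type) should give the diazoketone without diazomethane.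

**Step 4**
Reactants: 6 2,6-dihydroxybenzaldehyde
Product: 7 2-hydroxy-6-(TIPSO)benzaldehyde
Conditions: TIPSCl (1.0 eq), imidazole, CH2Cl2, 0 °C
Reagents that add atoms: chlorotriisopropylsilane, CC(C)[Si](Cl)(C(C)C)C(C)C
Why: Monosilylation should stop after one group, because the remaining OH is locked in a hydrogen bond to the aldehyde and resists a second bulky silyl chloride.

**Step 5**
Reactants: 3 [3,5-bis(TIPSO)phenyl]magnesium bromide (THF solution from step 2); 7 2-hydroxy-6-(TIPSO)benzaldehyde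
Product: 8 rac-2-{[3,5-bis(TIPSO)phenyl](hydroxy)methyl}-3-(TIPSO)phenol
Conditions: 3 (2.2 eq), THF, −20 → 0 °C; aq. NH4Cl
Reagents that add atoms: none
Why: Grignard addition to the aldehyde after the first equivalent has deprotonated the phenol; the carbinol centre is left racemic on purpose, because step 6 erases it.

**Step 6**
Reactants: 8 rac-2-{[3,5-bis(TIPSO)phenyl](hydroxy)methyl}-3-(TIPSO)phenol; 5 2-diazo-1-phenylethan-1-one
Product: 10 [(2R,3S)-3-[3,5-bis(TIPSO)phenyl]-4-(TIPSO)-2,3-dihydro-1-benzofuran-2-yl](phenyl)methanone (2,3-cis), via o-quinone methide 9 (not isolated)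
Conditions: 5 (1.5 eq), TRIP (10 mol%, one enantiomer, as required for 3S), 4 Å MS, CHCl3, 0 °C → rt
Reagents that add atoms: none
Why: Chiral phosphoric acid catalysed [4+1] annulation of an o-quinone methide with a diazoketone: the acid dehydrates 8 to 9 and holds it by hydrogen bonding while the diazo carbon adds to one face of the methide carbon (C3 set as S under catalyst control), and the phenol oxygen then displaces N2 to close the ring, cis at C2 by kinetic control.

**Step 7**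
Reactants: 10 the cis ketone
Product: 11 (2S,3S)-3-[3,5-bis(TIPSO)phenyl]-4-(TIPSO)-2,3-dihydro-1-benzofuran-2-yl benzoate (2,3-cis)
Conditions: mCPBA (2 eq), solid NaHCO3 buffer, CH2Cl2, 0 °C → rt
Reagents that add atoms: 3-chloroperoxybenzoic acid, OOC(=O)c1cccc(Cl)c1
Why: Baeyer–Villiger oxidation in which C2, a secondary carbon bearing the ring oxygen, should migrate in preference to phenyl and with retention, turning the acyl group into an anomeric leaving group without touching C3 (the descriptor at C2 changes only through the priorities).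

**Step 8**
Reactants: 11 the anomeric benzoate; 12 benzene-1,3-diol (resorcinol)
Product: 14 4-[(2S,3S)-3-[3,5-bis(TIPSO)phenyl]-4-(TIPSO)-2,3-dihydro-1-benzofuran-2-yl]benzene-1,3-diol (2,3-trans), via oxocarbenium ion 13 (not isolated)
Conditions: 12 (6 eq), BF3·OEt2 (0.3 eq), MeCN/CH2Cl2, −40 → 0 °C
Reagents that add atoms: none
Why: Friedel–Crafts C-arylation of an anomeric ester (as in aryl C-glycoside synthesis): excess resorcinol should attack ion 13 through its C4, anti to the C3 aryl group, and the 2,3-trans product is also the thermodynamic one because the p-hydroxybenzylic C2–O1 bond can reopen under the acid.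

**Step 9**
Reactants: 14 the resorcinol adduct
Product: 15 (2S,3S)-2-[2,4-bis(TIPSO)phenyl]-3-[3,5-bis(TIPSO)phenyl]-4-(TIPSO)-2,3-dihydro-1-benzofuran
Conditions: TIPSOTf (2.6 eq), 2,6-lutidine, CH2Cl2, 0 °C → rt
Reagents that add atoms: triisopropylsilyl trifluoromethanesulfonate, CC(C)[Si](OS(=O)(=O)C(F)(F)F)(C(C)C)C(C)C
Why: Silylation with the triflate caps both phenols, so that every activated position of this ring gains a bulky ortho neighbour before the key step.

**Step 10**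
Reactants: 1 5-bromobenzene-1,3-diol
Product: 17 2-bromo-4,6-dihydroxybenzaldehyde, via aryl iminium salt 16 (not isolated)
Conditions: POCl3, DMF, MeCN, 0 °C → rt; then H2O, 50 °C
Reagents that add atoms: N,N-dimethylformamide, CN(C)C=O; water, O
Why: Vilsmeier–Haack formylation at C4 of the resorcinol (ortho to one OH, para to the other), the usual site for this ring type; formate or phosphate esters on oxygen are hydrolysed in the aqueous heating.

**Step 11**
Reactants: 17 2-bromo-4,6-dihydroxybenzaldehyde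
Product: 18 2-bromo-6-hydroxy-4-(TIPSO)benzaldehyde
Conditions: TIPSCl (1.05 eq), imidazole, CH2Cl2, 0 °C
Reagents that add atoms: chlorotriisopropylsilane, CC(C)[Si](Cl)(C(C)C)C(C)C
Why: The 4-OH, para to the aldehyde, is the more acidic one and is not hydrogen-bonded to the carbonyl, so one bulky silyl chloride should go there selectively.

**Step 12**
Reactants: 3 [3,5-bis(TIPSO)phenyl]magnesium bromide (THF solution from step 2); 18 2-bromo-6-hydroxy-4-(TIPSO)benzaldehyde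
Product: 19 rac-3-bromo-2-{[3,5-bis(TIPSO)phenyl](hydroxy)methyl}-5-(TIPSO)phenol
Conditions: 3 (2.2 eq), THF, −20 → 0 °C; aq. NH4Cl
Reagents that add atoms: none
Why: Grignard addition as in step 5; an aryl Grignard reagent does not exchange with the ring bromide at this temperature, and the racemic carbinol centre is erased in step 13.

**Step 13**
Reactants: 19 the bromo carbinol; 5 2-diazo-1-phenylethan-1-one
Product: 21 [(2R,3S)-4-bromo-3-[3,5-bis(TIPSO)phenyl]-6-(TIPSO)-2,3-dihydro-1-benzofuran-2-yl](phenyl)methanone (2,3-cis), via o-quinone methide 20 (not isolated)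
Conditions: 5 (1.5 eq), TRIP (10 mol%, one enantiomer, as required for 3S), 4 Å MS, CHCl3, 0 °C → rt
Reagents that add atoms: none
Why: The same chiral phosphoric acid catalysed [4+1] annulation as in step 6: the silyloxy group para to the carbinol carbon assists formation of 20, the catalyst directs the diazo carbon to one face of the methide carbon (C3, S), and ring closure with loss of N2 gives the cis ketone.

**Step 14**
Reactants: 21 the bromo cis ketone
Product: 22 (2S,3S)-4-bromo-3-[3,5-bis(TIPSO)phenyl]-6-(TIPSO)-2,3-dihydro-1-benzofuran-2-yl benzoate (2,3-cis)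
Conditions: mCPBA (2 eq), solid NaHCO3 buffer, CH2Cl2, 0 °C → rt
Reagents that add atoms: 3-chloroperoxybenzoic acid, OOC(=O)c1cccc(Cl)c1
Why: Baeyer–Villiger oxidation with migration of the oxygen-bearing C2 in preference to phenyl and with retention, as in step 7; C3 is not involved.

**Step 15**
Reactants: 22 the bromo anomeric benzoate; 15 the penta-TIPS dihydrobenzofuran
Product: 24 (2S,3S)-4-bromo-3-[3,5-bis(TIPSO)phenyl]-2-{(2S,3S)-2-[2,4-bis(TIPSO)phenyl]-3-[3,5-bis(TIPSO)phenyl]-4-(TIPSO)-2,3-dihydro-1-benzofuran-7-yl}-6-(TIPSO)-2,3-dihydro-1-benzofuran, via oxocarbenium ion 23 (not isolated)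
Conditions: TMSOTf (0.2 eq), 4 Å MS, CH2Cl2, −78 → −40 °C; 22 (1.4 eq) added slowly to 15; Et3N quench
Reagents that add atoms: none
Why: The silyl triflate ionises the anomeric benzoate of 22 to the 2-oxocarbenium ion 23, and C7 of 15 attacks it in a Friedel–Crafts alkylation of the kind used to make aryl C-glycosides from anomeric esters; loss of the arene proton then frees benzoic acid and returns the acid that carries the chain. No ring is closed in this step, since both dihydrofuran rings are already in place. The new C2 centre is set by the C3 aryl group, which blocks its own face of the flat oxocarbenium ring and is backed by the flanking C4 bromine, so that the arene should enter anti and give the 2,3-trans (2S,3S) isomer. The step needs C7 over C5 of the same ring and over the two outer aryl rings of 15: C7 is ortho to ring O1 and para to the C4 silyloxy group, and it is the only activated position without a triisopropylsilyloxy neighbour. It also needs capture to outrun loss of the doubly benzylic C3 proton to the 3-arylbenzofuran, which low temperature, a non-basic counter-ion and a standing excess of 15 over the ion should favour.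

**Step 16**
Reactants: 24 the coupled bromide; 25 tert-butyldimethyl(4-vinylphenoxy)silane
Product: 26 (2S,3S)-4-[(E)-2-(4-TBSO-phenyl)ethenyl]-3-[3,5-bis(TIPSO)phenyl]-2-{(2S,3S)-2-[2,4-bis(TIPSO)phenyl]-3-[3,5-bis(TIPSO)phenyl]-4-(TIPSO)-2,3-dihydro-1-benzofuran-7-yl}-6-(TIPSO)-2,3-dihydro-1-benzofuran
Conditions: 25 (1.5 eq), Pd(P(t-Bu)3)2 (5 mol%), Cy2NMe, dioxane, 80 °C
Reagents that add atoms: none
Why: Mizoroki–Heck reaction of the hindered aryl bromide under bulky-phosphine conditions; syn insertion and syn β-hydride elimination should give the E-stilbene, and the amine base leaves the aryl silyl ethers and the stereocentres alone.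

**Step 17**
Reactants: 26 the nona-silyl ether
Product: 27 (2S,3S)-2-(2,4-dihydroxyphenyl)-3-(3,5-dihydroxyphenyl)-7-{(2S,3S)-3-(3,5-dihydroxyphenyl)-6-hydroxy-4-[(E)-2-(4-hydroxyphenyl)ethenyl]-2,3-dihydro-1-benzofuran-2-yl}-2,3-dihydro-1-benzofuran-4-ol (target)
Conditions: TBAF (12 eq), AcOH (12 eq), degassed THF, 0 °C → rt
Reagents that add atoms: none
Why: Fluoride cleaves all nine aryl silyl ethers, and the acetic acid buffer protonates the phenoxides at once, so that the p-hydroxybenzylic C2–O bonds should not open and the polyphenol should not be oxidised.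

**Compound list**

1 | 5-bromobenzene-1,3-diol | Oc1cc(O)cc(Br)c1 | starting material
2 | 1-bromo-3,5-bis(TIPSO)benzene | Brc1cc(O[Si](C(C)C)(C(C)C)C(C)C)cc(O[Si](C(C)C)(C(C)C)C(C)C)c1 | intermediate
3 | [3,5-bis(TIPSO)phenyl]magnesium bromide (titrated THF solution) | Br[Mg]c1cc(O[Si](C(C)C)(C(C)C)C(C)C)cc(O[Si](C(C)C)(C(C)C)C(C)C)c1 | intermediate
4 | 2-bromo-1-phenylethan-1-one | O=C(CBr)c1ccccc1 | starting material
5 | 2-diazo-1-phenylethan-1-one | O=C(C=[N+]=[N-])c1ccccc1 | intermediate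
6 | 2,6-dihydroxybenzaldehyde | O=Cc1c(O)cccc1O | starting material
7 | 2-hydroxy-6-(TIPSO)benzaldehyde | O=Cc1c(O)cccc1O[Si](C(C)C)(C(C)C)C(C)C | intermediate
8 | rac-2-{[3,5-bis(TIPSO)phenyl](hydroxy)methyl}-3-(TIPSO)phenol | OC(c1cc(O[Si](C(C)C)(C(C)C)C(C)C)cc(O[Si](C(C)C)(C(C)C)C(C)C)c1)c1c(O)cccc1O[Si](C(C)C)(C(C)C)C(C)C | intermediate
9 | 6-{[3,5-bis(TIPSO)phenyl]methylidene}-5-(TIPSO)cyclohexa-2,4-dien-1-one | O=C1C=CC=C(O[Si](C(C)C)(C(C)C)C(C)C)C1=Cc1cc(O[Si](C(C)C)(C(C)C)C(C)C)cc(O[Si](C(C)C)(C(C)C)C(C)C)c1 | intermediate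
10 | [(2R,3S)-3-[3,5-bis(TIPSO)phenyl]-4-(TIPSO)-2,3-dihydro-1-benzofuran-2-yl](phenyl)methanone | c1ccc(O[Si](C(C)C)(C(C)C)C(C)C)c2c1O[C@@H](C(=O)c1ccccc1)[C@H]2c1cc(O[Si](C(C)C)(C(C)C)C(C)C)cc(O[Si](C(C)C)(C(C)C)C(C)C)c1 | intermediate
11 | (2S,3S)-3-[3,5-bis(TIPSO)phenyl]-4-(TIPSO)-2,3-dihydro-1-benzofuran-2-yl benzoate | c1ccc(O[Si](C(C)C)(C(C)C)C(C)C)c2c1O[C@@H](OC(=O)c1ccccc1)[C@H]2c1cc(O[Si](C(C)C)(C(C)C)C(C)C)cc(O[Si](C(C)C)(C(C)C)C(C)C)c1 | intermediate
12 | benzene-1,3-diol | Oc1cccc(O)c1 | starting material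
13 | (3S)-3-[3,5-bis(TIPSO)phenyl]-4-(TIPSO)-3H-1-benzofuran-1-ium | c1ccc(O[Si](C(C)C)(C(C)C)C(C)C)c2c1[O+]=C[C@H]2c1cc(O[Si](C(C)C)(C(C)C)C(C)C)cc(O[Si](C(C)C)(C(C)C)C(C)C)c1 | intermediate
14 | 4-[(2S,3S)-3-[3,5-bis(TIPSO)phenyl]-4-(TIPSO)-2,3-dihydro-1-benzofuran-2-yl]benzene-1,3-diol | c1ccc(O[Si](C(C)C)(C(C)C)C(C)C)c2c1O[C@H](c1ccc(O)cc1O)[C@H]2c1cc(O[Si](C(C)C)(C(C)C)C(C)C)cc(O[Si](C(C)C)(C(C)C)C(C)C)c1 | intermediate
15 | (2S,3S)-2-[2,4-bis(TIPSO)phenyl]-3-[3,5-bis(TIPSO)phenyl]-4-(TIPSO)-2,3-dihydro-1-benzofuran | c1ccc(O[Si](C(C)C)(C(C)C)C(C)C)c2c1O[C@H](c1ccc(O[Si](C(C)C)(C(C)C)C(C)C)cc1O[Si](C(C)C)(C(C)C)C(C)C)[C@H]2c1cc(O[Si](C(C)C)(C(C)C)C(C)C)cc(O[Si](C(C)C)(C(C)C)C(C)C)c1 | intermediate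
16 | [(2-bromo-4,6-dihydroxyphenyl)methylidene]dimethylazanium dichlorophosphate | C[N+](C)=Cc1c(O)cc(O)cc1Br.[O-]P(Cl)(Cl)=O | intermediate
17 | 2-bromo-4,6-dihydroxybenzaldehyde | O=Cc1c(O)cc(O)cc1Br | intermediate
18 | 2-bromo-6-hydroxy-4-(TIPSO)benzaldehyde | O=Cc1c(O)cc(O[Si](C(C)C)(C(C)C)C(C)C)cc1Br | intermediate
19 | rac-3-bromo-2-{[3,5-bis(TIPSO)phenyl](hydroxy)methyl}-5-(TIPSO)phenol | OC(c1cc(O[Si](C(C)C)(C(C)C)C(C)C)cc(O[Si](C(C)C)(C(C)C)C(C)C)c1)c1c(O)cc(O[Si](C(C)C)(C(C)C)C(C)C)cc1Br | intermediate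
20 | 5-bromo-6-{[3,5-bis(TIPSO)phenyl]methylidene}-3-(TIPSO)cyclohexa-2,4-dien-1-one | O=C1C=C(O[Si](C(C)C)(C(C)C)C(C)C)C=C(Br)C1=Cc1cc(O[Si](C(C)C)(C(C)C)C(C)C)cc(O[Si](C(C)C)(C(C)C)C(C)C)c1 | intermediate
21 | [(2R,3S)-4-bromo-3-[3,5-bis(TIPSO)phenyl]-6-(TIPSO)-2,3-dihydro-1-benzofuran-2-yl](phenyl)methanone | Brc1cc(O[Si](C(C)C)(C(C)C)C(C)C)cc2c1[C@H](c1cc(O[Si](C(C)C)(C(C)C)C(C)C)cc(O[Si](C(C)C)(C(C)C)C(C)C)c1)[C@H](C(=O)c1ccccc1)O2 | intermediate
22 | (2S,3S)-4-bromo-3-[3,5-bis(TIPSO)phenyl]-6-(TIPSO)-2,3-dihydro-1-benzofuran-2-yl benzoate | Brc1cc(O[Si](C(C)C)(C(C)C)C(C)C)cc2c1[C@H](c1cc(O[Si](C(C)C)(C(C)C)C(C)C)cc(O[Si](C(C)C)(C(C)C)C(C)C)c1)[C@H](OC(=O)c1ccccc1)O2 | intermediate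
23 | (3S)-4-bromo-3-[3,5-bis(TIPSO)phenyl]-6-(TIPSO)-3H-1-benzofuran-1-ium | Brc1cc(O[Si](C(C)C)(C(C)C)C(C)C)cc2c1[C@H](c1cc(O[Si](C(C)C)(C(C)C)C(C)C)cc(O[Si](C(C)C)(C(C)C)C(C)C)c1)C=[O+]2 | intermediate
24 | (2S,3S)-4-bromo-3-[3,5-bis(TIPSO)phenyl]-2-{(2S,3S)-2-[2,4-bis(TIPSO)phenyl]-3-[3,5-bis(TIPSO)phenyl]-4-(TIPSO)-2,3-dihydro-1-benzofuran-7-yl}-6-(TIPSO)-2,3-dihydro-1-benzofuran | Brc1cc(O[Si](C(C)C)(C(C)C)C(C)C)cc2c1[C@H](c1cc(O[Si](C(C)C)(C(C)C)C(C)C)cc(O[Si](C(C)C)(C(C)C)C(C)C)c1)[C@@H](c1ccc(O[Si](C(C)C)(C(C)C)C(C)C)c3c1O[C@H](c1ccc(O[Si](C(C)C)(C(C)C)C(C)C)cc1O[Si](C(C)C)(C(C)C)C(C)C)[C@H]3c1cc(O[Si](C(C)C)(C(C)C)C(C)C)cc(O[Si](C(C)C)(C(C)C)C(C)C)c1)O2 | intermediate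
25 | tert-butyldimethyl(4-vinylphenoxy)silane | C=Cc1ccc(O[Si](C)(C)C(C)(C)C)cc1 | starting material
26 | nona-silyl ether of the target (eight TIPS, one TBS on the styryl phenol) | CC(C)(C)[Si](C)(C)Oc1ccc(/C=C/c2cc(O[Si](C(C)C)(C(C)C)C(C)C)cc3c2[C@H](c2cc(O[Si](C(C)C)(C(C)C)C(C)C)cc(O[Si](C(C)C)(C(C)C)C(C)C)c2)[C@@H](c2ccc(O[Si](C(C)C)(C(C)C)C(C)C)c4c2O[C@H](c2ccc(O[Si](C(C)C)(C(C)C)C(C)C)cc2O[Si](C(C)C)(C(C)C)C(C)C)[C@H]4c2cc(O[Si](C(C)C)(C(C)C)C(C)C)cc(O[Si](C(C)C)(C(C)C)C(C)C)c2)O3)cc1 | intermediate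
27 | (2S,3S)-2-(2,4-dihydroxyphenyl)-3-(3,5-dihydroxyphenyl)-7-{(2S,3S)-3-(3,5-dihydroxyphenyl)-6-hydroxy-4-[(E)-2-(4-hydroxyphenyl)ethenyl]-2,3-dihydro-1-benzofuran-2-yl}-2,3-dihydro-1-benzofuran-4-ol | Oc1ccc(/C=C/c2cc(O)cc3c2[C@H](c2cc(O)cc(O)c2)[C@@H](c2ccc(O)c4c2O[C@H](c2ccc(O)cc2O)[C@H]4c2cc(O)cc(O)c2)O3)cc1 | target

**Step count.** Total: 17 steps. Longest linear sequence: 10 steps (1 → 2 → 5 → 6 → 7 → 8 → 9 → 15 → 16 → 17).

**Steps most likely to fail**

Step 15 (key step). Ion 23 may lose its doubly benzylic C3 proton and aromatise faster than the hindered arene attacks, or the arene may react through C5 instead of C7. The fallback reverses the polarity and closes the ring last; it sets out from 15 and 22 and comes back to the route at 24. Compound 15 is brominated with NBS (CH2Cl2, −78 °C) at the same unshielded carbon to give the 7-bromide F1. Compound 22 is treated with DIBAL-H (CH2Cl2, −78 °C), which removes the benzoyl group and leaves the lactol F2. Bromine–lithium exchange on F1 (n-BuLi, THF, −78 °C) gives the aryllithium F3, which adds to the open hydroxy-aldehyde form of F2 (hydroxyl deprotonated beforehand with NaH) to give the diol F4. PPTS in CH2Cl2 then ionises the benzylic alcohol of F4, which is para to a silyloxy group, and the neighbouring phenol closes the C2–O1 bond to the thermodynamically preferred trans ring of 24.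

Step 13 (the same concern applies to step 6). Facial discrimination on an o-quinone methide that carries a substituent next to the methide carbon (Br here, TIPSO in step 6) may be poor, and acid-mediated O–H insertion of the diazoketone may compete. The fallback replaces catalyst control under acid by a stoichiometric chiral ylide under base; it sets out from 19 and comes back to the route at 24. Carbinol 19 is converted with p-toluenesulfinic acid (CH2Cl2, rt) into the sulfone F5. Quinidine or quinine, whichever pseudoenantiomer delivers the (3S) series, is alkylated with 4 to the N-phenacyl ammonium bromide F6. With Cs2CO3 in CH2Cl2, F5 loses sulfinate to give 20, F6 is deprotonated to its ylide F7, and conjugate addition followed by ring closure with loss of the alkaloid should give the trans ketone F8. F8 is the C2 epimer of 21; Baeyer–Villiger oxidation as in step 14 gives the trans benzoate F9, which ionises under the conditions of step 15 to the same ion 23 and hence 24.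

Step 14 (the same concern applies to step 7). The peracid may hydroxylate the silyloxy arenes, phenyl may migrate in place of C2, or the anomeric benzoate may lose benzoic acid during isolation. The fallback replaces the oxidative rearrangement by a Beckmann fragmentation; it sets out from 21 and comes back to the route at 24. Ketone 21 is condensed with hydroxylamine (NH2OH·HCl, pyridine, EtOH, 60 °C) to the oxime F10. MsCl and Et3N (CH2Cl2, −20 °C) give the oxime mesylate F11, which fragments with loss of benzonitrile because the ring oxygen stabilises the cation at C2. Capture by acetate (AcOH, Bu4NOAc) gives the anomeric acetate F12, which enters step 15 in place of 22 and converges on ion 23 and 24.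

**Further compounds**

F1 | step 15 | (2S,3S)-7-bromo-2-[2,4-bis(TIPSO)phenyl]-3-[3,5-bis(TIPSO)phenyl]-4-(TIPSO)-2,3-dihydro-1-benzofuran | Brc1ccc(O[Si](C(C)C)(C(C)C)C(C)C)c2c1O[C@H](c1ccc(O[Si](C(C)C)(C(C)C)C(C)C)cc1O[Si](C(C)C)(C(C)C)C(C)C)[C@H]2c1cc(O[Si](C(C)C)(C(C)C)C(C)C)cc(O[Si](C(C)C)(C(C)C)C(C)C)c1
F2 | step 15 | (3S)-4-bromo-3-[3,5-bis(TIPSO)phenyl]-6-(TIPSO)-2,3-dihydro-1-benzofuran-2-ol (anomer mixture) | Brc1cc(O[Si](C(C)C)(C(C)C)C(C)C)cc2c1[C@H](c1cc(O[Si](C(C)C)(C(C)C)C(C)C)cc(O[Si](C(C)C)(C(C)C)C(C)C)c1)C(O)O2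
F3 | step 15 | 7-lithio derivative of 15 | [Li]c1ccc(O[Si](C(C)C)(C(C)C)C(C)C)c2c1O[C@H](c1ccc(O[Si](C(C)C)(C(C)C)C(C)C)cc1O[Si](C(C)C)(C(C)C)C(C)C)[C@H]2c1cc(O[Si](C(C)C)(C(C)C)C(C)C)cc(O[Si](C(C)C)(C(C)C)C(C)C)c1
F4 | step 15 | (2S)-2-[2-bromo-6-hydroxy-4-(TIPSO)phenyl]-2-[3,5-bis(TIPSO)phenyl]-1-[7-yl of 15]ethan-1-ol (carbinol epimers) | OC(c1ccc(O[Si](C(C)C)(C(C)C)C(C)C)c2c1O[C@H](c1ccc(O[Si](C(C)C)(C(C)C)C(C)C)cc1O[Si](C(C)C)(C(C)C)C(C)C)[C@H]2c1cc(O[Si](C(C)C)(C(C)C)C(C)C)cc(O[Si](C(C)C)(C(C)C)C(C)C)c1)[C@@H](c1cc(O[Si](C(C)C)(C(C)C)C(C)C)cc(O[Si](C(C)C)(C(C)C)C(C)C)c1)c1c(O)cc(O[Si](C(C)C)(C(C)C)C(C)C)cc1Br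
F5 | step 13 | rac-3-bromo-2-{[3,5-bis(TIPSO)phenyl](4-methylbenzenesulfonyl)methyl}-5-(TIPSO)phenol | Cc1ccc(cc1)S(=O)(=O)C(c1cc(O[Si](C(C)C)(C(C)C)C(C)C)cc(O[Si](C(C)C)(C(C)C)C(C)C)c1)c1c(O)cc(O[Si](C(C)C)(C(C)C)C(C)C)cc1Br
F6 | step 13 | N-phenacylquinidinium or N-phenacylquininium bromide (configuration of the alkaloid not encoded in the SMILES of F6 and F7) | COC1=CC2=C(C=CN=C2C=C1)C(C3CC4CC[N+]3(CC(=O)C5=CC=CC=C5)CC4C=C)O.[Br-]
F7 | step 13 | N-phenacylquinidinium or N-phenacylquininium ylide | COC1=CC2=C(C=CN=C2C=C1)C(C3CC4CC[N+]3([CH-]C(=O)C5=CC=CC=C5)CC4C=C)O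
F8 | step 13 | [(2S,3S)-4-bromo-3-[3,5-bis(TIPSO)phenyl]-6-(TIPSO)-2,3-dihydro-1-benzofuran-2-yl](phenyl)methanone (2,3-trans) | Brc1cc(O[Si](C(C)C)(C(C)C)C(C)C)cc2c1[C@H](c1cc(O[Si](C(C)C)(C(C)C)C(C)C)cc(O[Si](C(C)C)(C(C)C)C(C)C)c1)[C@@H](C(=O)c1ccccc1)O2
F9 | step 13 | (2R,3S)-4-bromo-3-[3,5-bis(TIPSO)phenyl]-6-(TIPSO)-2,3-dihydro-1-benzofuran-2-yl benzoate (2,3-trans) | Brc1cc(O[Si](C(C)C)(C(C)C)C(C)C)cc2c1[C@H](c1cc(O[Si](C(C)C)(C(C)C)C(C)C)cc(O[Si](C(C)C)(C(C)C)C(C)C)c1)[C@@H](OC(=O)c1ccccc1)O2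
F10 | step 14 | oxime of 21 | Brc1cc(O[Si](C(C)C)(C(C)C)C(C)C)cc2c1[C@H](c1cc(O[Si](C(C)C)(C(C)C)C(C)C)cc(O[Si](C(C)C)(C(C)C)C(C)C)c1)[C@H](C(=NO)c1ccccc1)O2
F11 | step 14 | O-methanesulfonyl oxime of 21 | Brc1cc(O[Si](C(C)C)(C(C)C)C(C)C)cc2c1[C@H](c1cc(O[Si](C(C)C)(C(C)C)C(C)C)cc(O[Si](C(C)C)(C(C)C)C(C)C)c1)[C@H](C(=NOS(C)(=O)=O)c1ccccc1)O2
F12 | step 14 | (3S)-4-bromo-3-[3,5-bis(TIPSO)phenyl]-6-(TIPSO)-2,3-dihydro-1-benzofuran-2-yl acetate (anomer mixture) | Brc1cc(O[Si](C(C)C)(C(C)C)C(C)C)cc2c1[C@H](c1cc(O[Si](C(C)C)(C(C)C)C(C)C)cc(O[Si](C(C)C)(C(C)C)C(C)C)c1)C(OC(C)=O)O2
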